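**Retrosynthetic overview**

1. The strategy rests on C7: it is bonded to C8, which is para to O12 in ring C, and to the C6 carbonyl. The quinone methide (C7=C8, C9=C11–OH, C12=O) is therefore a dehydrated catechol 7‑hydroxy‑6‑ketone, and that α‑ketol is a benzoin product.
2. Key disconnection: C6–C7 (ring B) by carbene‑catalysed aldehyde–ketone benzoin of keto aldehyde 38, in which C9–C10 and ring E (C7–C8–C14–C2'–C1') are already in place.
3. Ring E: C7–C8 by Friedel–Crafts acylation; C1'–C2' by allylation of an α‑aryl ketone enolate anti to the cyclopropane CH2, which sets the spiro centre; C14–C2' by Negishi coupling with the enol triflate of sabina ketone.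
4. Ring A side: C9–C10 and the quaternary centre C10 by asymmetric palladium‑catalysed α‑arylation of 2,2,6‑trimethylcyclohexanone; C6 by methylenation and hydroboration, which sets C5.
5. Order of ring formation: rings C and A and the sabinane come with the starting materials, then ring E (step 16), ring B (step 22), and the quinone methide last (step 23).

Key step: step 22

Locants: abietane numbering for C1–C14; C1' is the carbinol carbon and C2' the spiro carbon of ring E; C3' and C4' are the sabinane CH2 groups, C5' carries the isopropyl group, C6' is the cyclopropane CH next to C2', C7' is the cyclopropane CH2.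

Reading of the target: H‑5 is cis to the C10 methyl (cis A/B fusion), C14 sits on the C2' face that carries C7'H2, and the C1' hydroxyl lies on the ring E face next to C6'.

Assumption: in the reagent‑controlled step 18 the named enantiomer of the ketone catalyst is the one the usual stereochemical models assign; its antipode is used if the sense proves opposite.

The catechol is carried as its acetonide, because the route passes through SnCl4 (step 16) and hot KOH (step 14).

**Route**

Step 1
Reactants: 1 3‑isopropylcatechol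
Product: 2 4‑isopropyl‑2,2‑dimethyl‑1,3‑benzodioxole
Conditions: Me2C(OMe)2, TsOH·H2O (cat.), toluene, reflux, MeOH removed
Reagents that add atoms: 2,2‑dimethoxypropane COC(C)(C)OC
Why: Acid‑catalysed ketal exchange (acetonide formation) ties both phenols into one small ring that should tolerate organolithiums, hot KOH and SnCl4 and leaves the ortho position C9 unencumbered.

Step 2
Reactants: 2 4‑isopropyl‑2,2‑dimethyl‑1,3‑benzodioxole
Product: 4 4‑bromo‑7‑isopropyl‑2,2‑dimethyl‑1,3‑benzodioxole, via C9 aryllithium 3 (not isolated)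
Conditions: s‑BuLi, TMEDA, THF, −78 → −20 °C; BrCH2CH2Br, −78 °C → rt
Reagents that add atoms: 1,2‑dibromoethane BrCCBr
Why: Directed ortho‑metalation: the only hydrogen ortho to a ring oxygen is at C9 (the other ortho site carries the isopropyl group), and the aryllithium is brominated by 1,2‑dibromoethane with loss of ethene.

Step 3
Reactants: 4 4‑bromo‑7‑isopropyl‑2,2‑dimethyl‑1,3‑benzodioxole; 5 2,2,6‑trimethylcyclohexanone (racemic)
Product: 6 (R)‑2‑(7‑isopropyl‑2,2‑dimethyl‑1,3‑benzodioxol‑4‑yl)‑2,6,6‑trimethylcyclohexanone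
Conditions: Pd2(dba)3 (2.5 mol %), BI‑DIME (6 mol %, the enantiomer that delivers the (R) product), NaOtBu, toluene, 80 °C
Reagents that add atoms: none
Why: Palladium‑catalysed asymmetric α‑arylation of a ketone enolate: 5 can enolise only at its methyl‑bearing carbon, so C–C reductive elimination forms the C9–C10 bond and the quaternary centre C10, the P‑chiral monophosphine distinguishing the enolate faces (racemic 5 converges through its planar enolate).

Step 4
Reactants: 6 (R)‑2‑aryl‑2,6,6‑trimethylcyclohexanone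
Product: 8 exocyclic alkene (C5=C6H2 in place of C5=O), via β‑hydroxysilane 7 (not isolated)
Conditions: Me3SiCH2Li, CeCl3, THF, −78 → 0 °C; H2O; then KH, THF, 50 °C
Reagents that add atoms: (trimethylsilyl)methyllithium [Li]C[Si](C)(C)C
Why: Peterson olefination: the small α‑silyl carbanion, made less basic by CeCl3, should add to the hindered non‑enolisable ketone, and the potassium alkoxide loses Me3SiOK by syn‑elimination, so the alkene forms without a carbocation and hence without 1,2‑aryl shift.

Step 5
Reactants: 8 exocyclic alkene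
Product: 10 primary alcohol (C6–OH; CH2OH cis to the aryl group, H‑5 cis to the C10 methyl), via C6 alkylborane 9 (not isolated)
Conditions: BH3·THF, THF, 0 °C → rt; then NaOH, H2O2, 0 °C → rt
Reagents that add atoms: hydrogen peroxide OO
Why: Hydroboration–oxidation: boron goes to the terminal carbon C6 and, because A(1,3) strain is expected to hold the C10 aryl group perpendicular to the alkene plane, the B–H adds from the face opposite the aryl group, which places H‑5 cis to the C10 methyl and sets C5.

Step 6
Reactants: 10 primary alcohol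
Product: 11 benzyl ether of 10
Conditions: NaH, BnBr, Bu4NI (cat.), THF/DMF, 0 °C → rt
Reagents that add atoms: benzyl bromide BrCc1ccccc1
Why: Williamson etherification gives a benzyl ether that should survive organolithiums, borane, hot KOH and SnCl4 and is removable later by hydrogenolysis.

Step 7
Reactants: 11 benzyl ether
Product: 12 C14 bromide of 11 (Br para to O11, ortho to the isopropyl group)
Conditions: NBS, MeCN, 0 °C, dark
Reagents that add atoms: N‑bromosuccinimide O=C1CCC(=O)N1Br
Why: Electrophilic aromatic bromination: C14 (para to O11, flanked only by the isopropyl group) should react in preference to C8 (para to O12), which is shielded by the quaternary ring A substituent on C9.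

Step 8
Reactants: 13 (+)‑sabinene
Product: 15 sabina ketone (5‑isopropylbicyclo[3.1.0]hexan‑2‑one, cyclopropane configuration as in 13), via ozonide 14 (not isolated)
Conditions: O3, CH2Cl2, −78 °C; then Me2S, −78 °C → rt
Reagents that add atoms: ozone [O-][O+]=O
Why: Ozonolysis with reductive work‑up cleaves the exocyclic methylene to the cyclopropyl ketone without touching the two stereocentres.

Step 9
Reactants: 15 sabina ketone
Product: 17 5‑isopropylbicyclo[3.1.0]hex‑2‑en‑2‑yl trifluoromethanesulfonate, via lithium enolate 16 (not isolated)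
Conditions: LDA, THF, −78 °C; then PhNTf2, −78 → 0 °C
Reagents that add atoms: N‑phenylbis(trifluoromethanesulfonimide) O=S(=O)(N(c1ccccc1)S(=O)(=O)C(F)(F)F)C(F)(F)F
Why: Kinetic enolate O‑triflation: enolisation is possible only toward the methylene carbon C3' (the other α‑carbon is the cyclopropane bridgehead), so a single enol triflate should form.

Step 10
Reactants: 12 C14 bromide; 17 enol triflate
Product: 20 aryl cyclopentene (C14 bonded to C2', C2'=C3'), via C14 aryllithium 18 (not isolated), via arylzinc chloride 19 (not isolated)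
Conditions: 12, t‑BuLi (2 equiv), THF, −78 °C; ZnCl2, −78 °C → rt; then 17, Pd2(dba)3 (2 mol %), SPhos (8 mol %), THF, 50 °C
Reagents that add atoms: none
Why: Negishi cross‑coupling: bromine–lithium exchange and transmetalation to zinc give an arylzinc that should couple with the alkenyl triflate under Pd/SPhos catalysis despite the ortho isopropyl group, forming the C14–C2' bond.

Step 11
Reactants: 20 aryl cyclopentene
Product: 22 trans‑2‑aryl alcohol (C3'–OH and C2'–H anti to C7'H2), via C3' alkylborane 21 (not isolated)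
Conditions: BH3·SMe2, THF, 0 °C → rt; then NaOH, H2O2
Reagents that add atoms: hydrogen peroxide OO
Why: Hydroboration–oxidation of the aryl‑substituted trisubstituted alkene puts boron on C3' (distal to the aryl group) from the face opposite the cyclopropane CH2; both new stereocentres are erased in steps 12 and 13.

Step 12
Reactants: 22 trans‑2‑aryl alcohol
Product: 23 α‑aryl ketone (C3'=O)
Conditions: Dess–Martin periodinane, NaHCO3, CH2Cl2, rt
Reagents that add atoms: none
Why: Dess–Martin oxidation of the secondary alcohol gives the α‑aryl ketone that makes C2' nucleophilic.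

Step 13
Reactants: 23 α‑aryl ketone
Product: 25 allyl ketone (C2' quaternary, allyl anti to C7'H2, aryl syn), via potassium enolate 24 (not isolated)
Conditions: KH, THF, 0 °C → rt; then allyl bromide, 0 °C → rt
Reagents that add atoms: allyl bromide C=CCBr
Why: Enolate C‑alkylation: the thermodynamic aryl‑conjugated enolate should be allylated at C2' on the face opposite the cyclopropane CH2, so the new C1'–C2' bond is anti and the aryl group ends syn to C7' as in the target, and any O‑allyl enol ether converges to 25 by Claisen rearrangement on warming.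

Step 14
Reactants: 25 allyl ketone
Product: 27 deoxygenated allyl compound (C3'H2), via hydrazone 26 (not isolated)
Conditions: N2H4·H2O, KOH, diethylene glycol, 130 °C, then 200 °C
Reagents that add atoms: none
Why: Wolff–Kishner reduction (Huang‑Minlon conditions) removes the auxiliary C3' carbonyl; the carbanion formed at C3' is not adjacent to the cyclopropane, and the acetal, the benzyl ether and the isolated allyl group should be stable to hot base.

Step 15
Reactants: 27 deoxygenated allyl compound
Product: 30 carboxylic acid (C2'–C1'H2–C7O2H), via diol 28 (not isolated), via aldehyde 29 (not isolated)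
Conditions: OsO4 (2 mol %), Oxone (KHSO5, 4 equiv), DMF, rt
Reagents that add atoms: potassium peroxymonosulfate [K+].[O-]S(=O)(=O)OO; water O
Why: Osmium‑catalysed oxidative cleavage (dihydroxylation, glycol fission, oxidation of the aldehyde by KHSO5) should turn the allyl group into the CH2CO2H unit that carries C1' and C7.

Step 16
Reactants: 30 carboxylic acid
Product: 32 spiro‑indanone (ring E closed: C7=O, C1'H2), via acid chloride 31 (not isolated)
Conditions: (COCl)2, DMF (cat.), CH2Cl2, 0 °C → rt; then SnCl4, CH2Cl2, −78 → −20 °C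
Reagents that add atoms: none
Why: Intramolecular Friedel–Crafts acylation: the acid chloride can reach only C8, the free position ortho to C14 and para to O12, so the five‑membered ring E should close as an indanone.

Step 17
Reactants: 32 spiro‑indanone
Product: 33 tert‑butyldimethylsilyl enol ether (C7(OSi)=C1'H)
Conditions: TBSOTf, Et3N, CH2Cl2, 0 °C
Reagents that add atoms: tert‑butyldimethylsilyl trifluoromethanesulfonate CC(C)(C)[Si](C)(C)OS(=O)(=O)C(F)(F)F
Why: Silyl enol ether formation; the ketone can enolise only toward C1'.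

Step 18
Reactants: 33 silyl enol ether
Product: 35 α‑hydroxy ketone (C1'–OH on the ring E face next to C6'), via silyloxy epoxide 34 (not isolated)
Conditions: L‑fructose‑derived ketone 1,2:4,5‑di‑O‑isopropylidene‑L‑erythro‑2,3‑hexodiulo‑2,6‑pyranose (30 mol %), Oxone (KHSO5), K2CO3, Bu4NHSO4, MeCN/CH2(OMe)2/aq. borate buffer pH 10.5, 0 °C; then AcOH/THF/H2O
Reagents that add atoms: potassium peroxymonosulfate [K+].[O-]S(=O)(=O)OO
Why: Asymmetric Rubottom oxidation by Shi epoxidation: the two faces at C1' are flanked by C3'H2 and C6'H and differ little, so the chiral dioxirane should control the face, delivering oxygen syn to C6', and hydrolysis of the silyloxy epoxide gives the α‑hydroxy ketone.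

Step 19
Reactants: 35 α‑hydroxy ketone
Product: 36 C1' tert‑butyldimethylsilyl ether
Conditions: TBSOTf, 2,6‑lutidine, CH2Cl2, −78 → 0 °C
Reagents that add atoms: tert‑butyldimethylsilyl trifluoromethanesulfonate CC(C)(C)[Si](C)(C)OS(=O)(=O)C(F)(F)F
Why: Silylation with the triflate protects the hindered secondary hydroxyl and provides the α‑silyloxy ketone that serves as the acceptor in step 22.

Step 20
Reactants: 36 silyl ether
Product: 37 primary alcohol (C6–OH free)
Conditions: H2 (1 atm), Pd/C, EtOAc, rt
Reagents that add atoms: none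
Why: Catalytic hydrogenolysis removes the benzyl ether; the doubly ortho‑substituted aryl ketone, the silyl ether, the acetal and the cyclopropane (not conjugated to the arene) should be inert under one atmosphere of hydrogen.

Step 21
Reactants: 37 primary alcohol
Product: 38 keto aldehyde (C6 aldehyde on ring A, C7 ketone in ring E)
Conditions: Dess–Martin periodinane, NaHCO3, CH2Cl2, 0 °C → rt
Reagents that add atoms: none
Why: Dess–Martin oxidation gives the aldehyde under buffered neutral conditions, so C5, which lies α to the new aldehyde between two quaternary carbons, should keep its configuration.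

Step 22
Reactants: 38 keto aldehyde
Product: 39 protected 7‑hydroxy‑6‑ketone (ring B closed)
Conditions: 2‑(pentafluorophenyl)‑6,7‑dihydro‑5H‑pyrrolo[2,1‑c][1,2,4]triazol‑2‑ium tetrafluoroborate (20 mol %), iPr2NEt (20 mol %), toluene, 60 °C
Reagents that add atoms: none
Why: Deprotonation of the triazolium salt gives the carbene, which adds to the C6 aldehyde; proton transfer forms the enaminol (Breslow intermediate), whose nucleophilic C6 attacks the C7 aryl ketone, and collapse of the adduct releases the carbene and the tertiary α‑ketol. The closest known reaction is the carbene‑catalysed intramolecular crossed aldehyde–ketone benzoin cyclisation that gives five‑ and six‑membered cyclic α‑ketols. Ring B is closed by a 6‑exo‑trig attack on the ketone carbonyl, forming C6–C7 at the junction shared with ring E. The new stereocentre C7 is set by the substrate, the tethered enaminol approaching the ketone face opposite the C1' silyloxy group, and this centre is erased in step 23, so either outcome serves. The step needs chemoselectivity (aldehyde as donor, ketone as acceptor) and retention of C5: only the aldehyde can form a Breslow intermediate, the ketone is the sole acceptor within reach and is activated by its α‑silyloxy group, and C5–H, buried between two quaternary carbons, should not be removed by the weak amine base. The reaction is an isomerisation, so no redox adjustment follows.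

Step 23
Reactants: 39 protected 7‑hydroxy‑6‑ketone
Product: 41 target quinone methide CNP0178265.2, via free catechol ketol 40 (not isolated)
Conditions: TFA/H2O (9:1), 0 °C → rt
Reagents that add atoms: none
Why: Acid hydrolysis removes the acetonide and the silyl ether, and the tertiary C7 carbinol, para to the freed O12 phenol, should lose water by acid‑catalysed 1,6‑elimination (para‑quinone methide formation) to give the C7=C8, C9=C11–OH, C12=O chromophore without any redox step.

**Compound list**

1 | 3‑isopropylcatechol | CC(C)c1cccc(O)c1O | starting material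
2 | 4‑isopropyl‑2,2‑dimethyl‑1,3‑benzodioxole | CC(C)c1cccc2OC(C)(C)Oc12 | intermediate
3 | (4‑isopropyl‑2,2‑dimethyl‑1,3‑benzodioxol‑7‑yl)lithium (C9 aryllithium) | CC(C)c1ccc([Li])c2OC(C)(C)Oc12 | intermediate (not isolated)
4 | 4‑bromo‑7‑isopropyl‑2,2‑dimethyl‑1,3‑benzodioxole | CC(C)c1ccc(Br)c2OC(C)(C)Oc12 | intermediate
5 | 2,2,6‑trimethylcyclohexanone (racemic) | CC1CCCC(C)(C)C1=O | starting material
6 | (R)‑2‑(7‑isopropyl‑2,2‑dimethyl‑1,3‑benzodioxol‑4‑yl)‑2,6,6‑trimethylcyclohexanone | CC(C)c1ccc(c2OC(C)(C)Oc12)[C@@]1(C)CCCC(C)(C)C1=O | intermediate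
7 | β‑hydroxysilane: 1‑[(trimethylsilyl)methyl]cyclohexanol adduct of 6 (carbinol configuration undefined) | CC(C)c1ccc(c2OC(C)(C)Oc12)[C@@]1(C)CCCC(C)(C)C1(O)C[Si](C)(C)C | intermediate (not isolated)
8 | exocyclic alkene: 6 with C5=CH2 in place of C5=O | CC(C)c1ccc(c2OC(C)(C)Oc12)[C@@]1(C)CCCC(C)(C)C1=C | intermediate
9 | C6 alkylborane from 8 (H‑5 cis to C10 methyl) | CC(C)c1ccc(c2OC(C)(C)Oc12)[C@@]1(C)CCCC(C)(C)[C@H]1CB | intermediate (not isolated)
10 | primary alcohol: (2‑aryl‑2,6,6‑trimethylcyclohexyl)methanol, CH2OH cis to aryl, H‑5 cis to C10 methyl | CC(C)c1ccc(c2OC(C)(C)Oc12)[C@@]1(C)CCCC(C)(C)[C@H]1CO | intermediate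
11 | benzyl ether of 10 | CC(C)c1ccc(c2OC(C)(C)Oc12)[C@@]1(C)CCCC(C)(C)[C@H]1COCc1ccccc1 | intermediate
12 | C14 bromide of 11 | CC(C)c1c(Br)cc(c2OC(C)(C)Oc12)[C@@]1(C)CCCC(C)(C)[C@H]1COCc1ccccc1 | intermediate
13 | (+)‑sabinene, (1R,5R) | C=C1CC[C@]2(C(C)C)C[C@@H]21 | starting material
14 | secondary ozonide of 13 (spiro 1,2,4‑trioxolane) | C1OC2(OO1)CC[C@]3(C(C)C)C[C@@H]32 | intermediate (not isolated)
15 | sabina ketone, 5‑isopropylbicyclo[3.1.0]hexan‑2‑one | O=C1CC[C@]2(C(C)C)C[C@@H]21 | intermediate
16 | lithium enolate of 15 | [Li]OC1=CC[C@]2(C(C)C)C[C@@H]21 | intermediate (not isolated)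
17 | 5‑isopropylbicyclo[3.1.0]hex‑2‑en‑2‑yl trifluoromethanesulfonate | O=S(=O)(OC1=CC[C@]2(C(C)C)C[C@@H]21)C(F)(F)F | intermediate
18 | C14 aryllithium from 12 | CC(C)c1c([Li])cc(c2OC(C)(C)Oc12)[C@@]1(C)CCCC(C)(C)[C@H]1COCc1ccccc1 | intermediate (not isolated)
19 | C14 arylzinc chloride | CC(C)c1c([Zn]Cl)cc(c2OC(C)(C)Oc12)[C@@]1(C)CCCC(C)(C)[C@H]1COCc1ccccc1 | intermediate (not isolated)
20 | aryl cyclopentene: C14 bonded to C2' of the 5‑isopropylbicyclo[3.1.0]hex‑2‑en‑2‑yl group | CC(C)c1c(C2=CC[C@]3(C(C)C)C[C@@H]32)cc(c2OC(C)(C)Oc12)[C@@]1(C)CCCC(C)(C)[C@H]1COCc1ccccc1 | intermediate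
21 | C3' alkylborane (B on C3' and H on C2' anti to C7'H2) | CC(C)c1c([C@@H]2[C@@H](B)C[C@]3(C(C)C)C[C@@H]32)cc(c2OC(C)(C)Oc12)[C@@]1(C)CCCC(C)(C)[C@H]1COCc1ccccc1 | intermediate (not isolated)
22 | trans‑2‑aryl alcohol (C3'–OH anti to C7'H2, aryl syn) | CC(C)c1c([C@@H]2[C@@H](O)C[C@]3(C(C)C)C[C@@H]32)cc(c2OC(C)(C)Oc12)[C@@]1(C)CCCC(C)(C)[C@H]1COCc1ccccc1 | intermediate
23 | α‑aryl ketone (C3'=O) | CC(C)c1c([C@@H]2C(=O)C[C@]3(C(C)C)C[C@@H]32)cc(c2OC(C)(C)Oc12)[C@@]1(C)CCCC(C)(C)[C@H]1COCc1ccccc1 | intermediate
24 | potassium enolate of 23 (C2'=C3'–OK) | CC(C)c1c(C2=C(O[K])C[C@]3(C(C)C)C[C@@H]32)cc(c2OC(C)(C)Oc12)[C@@]1(C)CCCC(C)(C)[C@H]1COCc1ccccc1 | intermediate (not isolated)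
25 | allyl ketone (C2' quaternary; allyl anti to C7'H2, aryl syn) | CC(C)c1c([C@]2(CC=C)C(=O)C[C@]3(C(C)C)C[C@@H]32)cc(c2OC(C)(C)Oc12)[C@@]1(C)CCCC(C)(C)[C@H]1COCc1ccccc1 | intermediate
26 | hydrazone of 25 | CC(C)c1c([C@]2(CC=C)C(=NN)C[C@]3(C(C)C)C[C@@H]32)cc(c2OC(C)(C)Oc12)[C@@]1(C)CCCC(C)(C)[C@H]1COCc1ccccc1 | intermediate (not isolated)
27 | deoxygenated allyl compound (C3'H2) | CC(C)c1c([C@]2(CC=C)CC[C@]3(C(C)C)C[C@@H]32)cc(c2OC(C)(C)Oc12)[C@@]1(C)CCCC(C)(C)[C@H]1COCc1ccccc1 | intermediate
28 | 1,2‑diol from the allyl group of 27 (carbinol configuration undefined) | CC(C)c1c([C@]2(CC(O)CO)CC[C@]3(C(C)C)C[C@@H]32)cc(c2OC(C)(C)Oc12)[C@@]1(C)CCCC(C)(C)[C@H]1COCc1ccccc1 | intermediate (not isolated)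
29 | aldehyde C2'–CH2–CHO | CC(C)c1c([C@]2(CC=O)CC[C@]3(C(C)C)C[C@@H]32)cc(c2OC(C)(C)Oc12)[C@@]1(C)CCCC(C)(C)[C@H]1COCc1ccccc1 | intermediate (not isolated)
30 | carboxylic acid C2'–C1'H2–C7O2H | CC(C)c1c([C@]2(CC(=O)O)CC[C@]3(C(C)C)C[C@@H]32)cc(c2OC(C)(C)Oc12)[C@@]1(C)CCCC(C)(C)[C@H]1COCc1ccccc1 | intermediate
31 | acid chloride of 30 | CC(C)c1c([C@]2(CC(=O)Cl)CC[C@]3(C(C)C)C[C@@H]32)cc(c2OC(C)(C)Oc12)[C@@]1(C)CCCC(C)(C)[C@H]1COCc1ccccc1 | intermediate (not isolated)
32 | spiro‑indanone (ring E: C7=O, C1'H2; spiro at C2'; ring A with CH2OBn) | CC(C)c1c2c(c(c5OC(C)(C)Oc15)[C@@]1(C)CCCC(C)(C)[C@H]1COCc1ccccc1)C(=O)C[C@]23CC[C@]4(C(C)C)C[C@@H]43 | intermediate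
33 | tert‑butyldimethylsilyl enol ether of 32 (C7(OSi)=C1'H) | CC(C)c1c2c(c(c5OC(C)(C)Oc15)[C@@]1(C)CCCC(C)(C)[C@H]1COCc1ccccc1)C(O[Si](C)(C)C(C)(C)C)=C[C@]23CC[C@]4(C(C)C)C[C@@H]43 | intermediate
34 | silyloxy epoxide (C7–C1' epoxide, oxygen on the face next to C6') | CC(C)c1c2c(c(c5OC(C)(C)Oc15)[C@@]1(C)CCCC(C)(C)[C@H]1COCc1ccccc1)[C@@]6(O[Si](C)(C)C(C)(C)C)O[C@H]6[C@]23CC[C@]4(C(C)C)C[C@@H]43 | intermediate (not isolated)
35 | α‑hydroxy ketone (C7=O, C1'–OH on the face next to C6') | CC(C)c1c2c(c(c5OC(C)(C)Oc15)[C@@]1(C)CCCC(C)(C)[C@H]1COCc1ccccc1)C(=O)[C@@H](O)[C@]23CC[C@]4(C(C)C)C[C@@H]43 | intermediate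
36 | C1' tert‑butyldimethylsilyl ether of 35 | CC(C)c1c2c(c(c5OC(C)(C)Oc15)[C@@]1(C)CCCC(C)(C)[C@H]1COCc1ccccc1)C(=O)[C@@H](O[Si](C)(C)C(C)(C)C)[C@]23CC[C@]4(C(C)C)C[C@@H]43 | intermediate
37 | primary alcohol (C6–OH) from 36 | CC(C)c1c2c(c(c5OC(C)(C)Oc15)[C@@]1(C)CCCC(C)(C)[C@H]1CO)C(=O)[C@@H](O[Si](C)(C)C(C)(C)C)[C@]23CC[C@]4(C(C)C)C[C@@H]43 | intermediate
38 | keto aldehyde, key‑step precursor (C6 aldehyde, C7 ketone, C9–C10 in place) | CC(C)c1c2c(c(c5OC(C)(C)Oc15)[C@@]1(C)CCCC(C)(C)[C@H]1C=O)C(=O)[C@@H](O[Si](C)(C)C(C)(C)C)[C@]23CC[C@]4(C(C)C)C[C@@H]43 | intermediate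
39 | protected 7‑hydroxy‑6‑ketone, key‑step product (ring B closed) | CC(C)c1c2c3[C@](O)(C(=O)[C@@H]4C(C)(C)CCC[C@]4(C)c3c5OC(C)(C)Oc15)[C@@H](O[Si](C)(C)C(C)(C)C)[C@]21CC[C@]2(C(C)C)C[C@@H]21 | intermediate
40 | free catechol 7‑hydroxy‑6‑ketone (1',7,11,12‑tetrol) | CC(C)c1c2c3[C@](O)(C(=O)[C@@H]4C(C)(C)CCC[C@]4(C)c3c(O)c1O)[C@@H](O)[C@]21CC[C@]2(C(C)C)C[C@@H]21 | intermediate (not isolated)
41 | CNP0178265.2, 11‑hydroxy quinone methide | CC(C)C1=C2C3=C(C(=O)[C@@H]4C(C)(C)CCC[C@]4(C)C3=C(O)C1=O)[C@@H](O)[C@]21CC[C@]2(C(C)C)C[C@@H]21 | target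

**Step count and risks**

Total: 23 steps. Longest linear sequence: 21 steps (steps 1–7 and 10–23, from 3‑isopropylcatechol); the sabinene branch (steps 8 and 9) joins at step 10.

The three steps most likely to fail:

Step 22. The carbene may fail to add to an aldehyde held between two quaternary carbons, so that no Breslow intermediate forms, or prolonged heating with base may erode the C5 configuration. The fallback sets out from 38: samarium diiodide (SmI2, HMPA, THF, −78 °C) would reduce the aryl ketone to its ketyl, which adds to the aldehyde in a six‑membered pinacol‑type closure to give the 6,7‑diol F1. Oxidation of its secondary C6 hydroxyl with Dess–Martin periodinane (the tertiary C7 hydroxyl cannot be oxidised) comes back to the route at 39.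

Step 3. Reductive elimination at the congested tetrasubstituted enolate may be slow and the enantioselectivity may erode. The fallback sets out from 4: palladium‑catalysed α‑arylation of cyclohexanone (Pd2(dba)3, XPhos, NaOtBu, toluene) should give the racemic 2‑arylcyclohexanone F2. Asymmetric phase‑transfer methylation (MeI, 50 % aq. KOH, toluene, chiral N‑spiro binaphthyl quaternary ammonium bromide) would then set the quaternary centre in the (R)‑2‑aryl‑2‑methylcyclohexanone F3. Exhaustive methylation of the only remaining enolisable position (NaH, MeI, THF) comes back to the route at 6.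

Step 18. Oxygen transfer to C1' may show poor or inverted facial selectivity, because the substrate itself offers almost no bias. The fallback sets out from 32: NaBH4 reduction gives the indanol F4, and acid‑catalysed dehydration (TsOH, toluene, 80 °C) gives the indene F5. Jacobsen–Katsuki epoxidation of this cis‑disubstituted aryl alkene ((R,R)‑(salen)MnCl, NaOCl, 4‑phenylpyridine N‑oxide) should give the epoxide F6 with oxygen on the face next to C6'. Oxidative opening at the benzylic carbon C7 (DMSO, cat. TfOH, then Et3N) comes back to the route at 35.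

**Further compounds**

F1 | step 22 | 6,7‑diol from ketyl–aldehyde coupling of 38 (C6 carbinol configuration undefined) | CC(C)c1c2c3[C@](O)(C(O)[C@@H]4C(C)(C)CCC[C@]4(C)c3c5OC(C)(C)Oc15)[C@@H](O[Si](C)(C)C(C)(C)C)[C@]21CC[C@]2(C(C)C)C[C@@H]21
F2 | step 3 | racemic 2‑(7‑isopropyl‑2,2‑dimethyl‑1,3‑benzodioxol‑4‑yl)cyclohexanone | CC(C)c1ccc(c2OC(C)(C)Oc12)C1CCCCC1=O
F3 | step 3 | (R)‑2‑(7‑isopropyl‑2,2‑dimethyl‑1,3‑benzodioxol‑4‑yl)‑2‑methylcyclohexanone | CC(C)c1ccc(c2OC(C)(C)Oc12)[C@@]1(C)CCCCC1=O
F4 | step 18 | indanol from 32 (C7–OH, configuration undefined) | CC(C)c1c2c(c(c5OC(C)(C)Oc15)[C@@]1(C)CCCC(C)(C)[C@H]1COCc1ccccc1)C(O)C[C@]23CC[C@]4(C(C)C)C[C@@H]43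
F5 | step 18 | indene (C7=C1') | CC(C)c1c2c(c(c5OC(C)(C)Oc15)[C@@]1(C)CCCC(C)(C)[C@H]1COCc1ccccc1)C=C[C@]23CC[C@]4(C(C)C)C[C@@H]43
F6 | step 18 | C7–C1' epoxide of F5, oxygen on the face next to C6' | CC(C)c1c2c(c(c5OC(C)(C)Oc15)[C@@]1(C)CCCC(C)(C)[C@H]1COCc1ccccc1)[C@H]6O[C@H]6[C@]23CC[C@]4(C(C)C)C[C@@H]43
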